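**Assumption:** the target has no stereocentre and no stereogenic axis (it is achiral), so "single enantiomer" needs no stereocontrol and no SMILES carries stereodescriptors.

## Retrosynthetic overview

1. Target 18 ⇒ global hydrogenolysis of the fully protected tridepside 17 (five benzyl ethers, one benzyl ester, one diphenylmethylene ketal).
2. Both depside carbonyls are cut at the C(aryl)–C(=O) bond, not at the acyl–O bond. Each C=O is carbon monoxide inserted by Pd between an aryl halide and a phenol, so no activated gallic acid is used.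
3. The order is set by halide reactivity: ring-C aryl iodide + CO + ring-B bromophenol first (60 °C, C–Br untouched), then ring-B aryl bromide + CO + ring-A phenol (80 °C).
4. Blocks: ring A = benzyl gallate 3,4-O-diphenylmethylene ketal 5; ring B = 2,6-bis(benzyloxy)-4-bromophenol 14 (SNAr, then Dakin); ring C = 5-iodo-1,2,3-tris(benzyloxy)benzene 8.
5. No ring is constructed. All three benzene rings are bought (C, B, A are joined in that order); the only ring formed is the temporary dioxole ketal on ring A (step 2), removed in step 9.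

## Route

**Step 1**
Reactants: 1 gallic acid (3,4,5-trihydroxybenzoic acid); 2 benzyl bromide
Product: 3 benzyl gallate (benzyl 3,4,5-trihydroxybenzoate)
Conditions: BnBr (1.05 equiv), KHCO3 (1.2 equiv), DMF, rt
Reagents that add atoms: benzyl bromide (2), BrCc1ccccc1
Why: Chemoselective carboxylate O-alkylation (SN2 esterification); hydrogencarbonate deprotonates only the CO2H (pKa ≈ 4.4), not the phenols (pKa ≥ 8.7), so only the benzyl ester forms.

**Step 2**
Reactants: 3 benzyl gallate; 4 dichlorodiphenylmethane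
Product: 5 benzyl 7-hydroxy-2,2-diphenyl-1,3-benzodioxole-5-carboxylate (benzyl gallate with the 3,4-oxygens bridged by CPh2, one meta-OH free)
Conditions: Ph2CCl2 (1.2 equiv), K2CO3, MeCN, rt
Reagents that add atoms: dichlorodiphenylmethane (4), ClC(Cl)(c1ccccc1)c1ccccc1
Why: Diphenylmethylene catechol-ketal formation; the gem-dichloride can only bridge two adjacent phenols, and 3,4- and 4,5-bridging are the same by symmetry, so exactly one meta-OH is left free.

**Step 3**
Reactants: 6 5-iodo-1,2,3-trimethoxybenzene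
Product: 7 5-iodobenzene-1,2,3-triol (5-iodopyrogallol)
Conditions: BBr3 (3.5 equiv), CH2Cl2, −78 °C → rt; H2O
Reagents that add atoms: none
Why: Lewis-acid aryl methyl ether cleavage with BBr3; the aryl iodide is inert to these conditions.

**Step 4**
Reactants: 7 5-iodobenzene-1,2,3-triol; 2 benzyl bromide
Product: 8 5-iodo-1,2,3-tris(benzyloxy)benzene
Conditions: BnBr (3.5 equiv), K2CO3, DMF, 60 °C, Ar
Reagents that add atoms: benzyl bromide (2), BrCc1ccccc1
Why: Threefold Williamson ether synthesis, run under argon because the pyrogallol anion is air-sensitive.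

**Step 5**
Reactants: 9 4-bromo-2,6-difluorobenzaldehyde; 10 benzyl alcohol
Product: 11 2,6-bis(benzyloxy)-4-bromobenzaldehyde
Conditions: BnOH (2.4 equiv), NaH (2.3 equiv), THF, 0 °C; then 9, 0 → 40 °C
Reagents that add atoms: benzyl alcohol (10), OCc1ccccc1
Why: Double nucleophilic aromatic substitution (SNAr); both fluorides are ortho to the formyl group and fluoride is displaced far faster than the para bromide, while pre-formed alkoxide at low temperature limits Tishchenko/Cannizzaro side reactions.

**Step 6**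
Reactants: 11 2,6-bis(benzyloxy)-4-bromobenzaldehyde; 12 meta-chloroperoxybenzoic acid (mCPBA)
Product: 14 2,6-bis(benzyloxy)-4-bromophenol, via aryl formate 13 (not isolated)
Conditions: mCPBA (1.2 equiv), CH2Cl2, 0 °C → rt; aq. Na2S2O3 wash; then K2CO3 (cat.), MeOH, rt
Reagents that add atoms: mCPBA (12), OOC(=O)c1cccc(Cl)c1
Why: Dakin-type Baeyer–Villiger oxidation; the electron-rich 2,6-dialkoxyaryl group migrates in preference to H, and the resulting aryl formate is methanolysed under mild base.

**Step 7**
Reactants: 8 5-iodo-1,2,3-tris(benzyloxy)benzene; 14 2,6-bis(benzyloxy)-4-bromophenol (1.1 equiv); 15 carbon monoxide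
Product: 16 2,6-bis(benzyloxy)-4-bromophenyl 3,4,5-tris(benzyloxy)benzoate
Conditions: CO (1 atm), PdCl2(PPh3)2 (3 mol%), Et3N (3 equiv), toluene, 60 °C
Reagents that add atoms: carbon monoxide (15), [C-]#[O+]
Why: Palladium-catalysed aryloxycarbonylation (Heck carbonylation) by oxidative addition into C–I, CO insertion and phenoxide capture of the acylpalladium; under CO with PPh3 at 60 °C the C–Br bond of 14 does not add to Pd, so 14 acts only as the nucleophile.

**Step 8**
Reactants: 16 2,6-bis(benzyloxy)-4-bromophenyl 3,4,5-tris(benzyloxy)benzoate; 5 benzyl 7-hydroxy-2,2-diphenyl-1,3-benzodioxole-5-carboxylate (1.2 equiv); 15 carbon monoxide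
Product: 17 benzyl 7-({3,5-bis(benzyloxy)-4-[3,4,5-tris(benzyloxy)benzoyloxy]benzoyl}oxy)-2,2-diphenyl-1,3-benzodioxole-5-carboxylate
Conditions: CO (1 atm), Pd(OAc)2 (5 mol%), Xantphos (6 mol%), Et3N (2 equiv), toluene, 80 °C
Reagents that add atoms: carbon monoxide (15), [C-]#[O+]
Why: Second Pd-catalysed aryloxycarbonylation, now at the aryl bromide, using wide-bite-angle Xantphos, which allows ArBr carbonylation at 1 atm CO and 80 °C; the weak amine base and non-polar solvent keep phenoxide trans-esterification of the existing depside ester slow.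

**Step 9**
Reactants: 17 protected tridepside
Product: 18 3-{[3,5-dihydroxy-4-(3,4,5-trihydroxybenzoyloxy)benzoyl]oxy}-4,5-dihydroxybenzoic acid (target)
Conditions: H2 (1 atm), 10% Pd/C, THF–EtOAc (AcOH cat.), rt
Reagents that add atoms: none
Why: Global hydrogenolysis cleaves the five benzyl ethers, the benzyl ester and the diphenylmethylene ketal while aryl esters are inert, and the neutral to slightly acidic aprotic medium avoids depside acyl migration and solvolysis.

## Compound list

1 | gallic acid | O=C(O)c1cc(O)c(O)c(O)c1 | starting material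
2 | benzyl bromide | BrCc1ccccc1 | starting material
3 | benzyl gallate | O=C(OCc1ccccc1)c1cc(O)c(O)c(O)c1 | intermediate
4 | dichlorodiphenylmethane | ClC(Cl)(c1ccccc1)c1ccccc1 | starting material
5 | benzyl 7-hydroxy-2,2-diphenyl-1,3-benzodioxole-5-carboxylate | O=C(OCc1ccccc1)c1cc(O)c2OC(c3ccccc3)(c3ccccc3)Oc2c1 | intermediate
6 | 5-iodo-1,2,3-trimethoxybenzene | COc1cc(I)cc(OC)c1OC | starting material
7 | 5-iodobenzene-1,2,3-triol | Oc1cc(I)cc(O)c1O | intermediate
8 | 5-iodo-1,2,3-tris(benzyloxy)benzene | Ic1cc(OCc2ccccc2)c(OCc2ccccc2)c(OCc2ccccc2)c1 | intermediate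
9 | 4-bromo-2,6-difluorobenzaldehyde | O=Cc1c(F)cc(Br)cc1F | starting material
10 | benzyl alcohol | OCc1ccccc1 | starting material
11 | 2,6-bis(benzyloxy)-4-bromobenzaldehyde | O=Cc1c(OCc2ccccc2)cc(Br)cc1OCc1ccccc1 | intermediate
12 | meta-chloroperoxybenzoic acid | OOC(=O)c1cccc(Cl)c1 | starting material
13 | 2,6-bis(benzyloxy)-4-bromophenyl formate | O=COc1c(OCc2ccccc2)cc(Br)cc1OCc1ccccc1 | intermediate
14 | 2,6-bis(benzyloxy)-4-bromophenol | Oc1c(OCc2ccccc2)cc(Br)cc1OCc1ccccc1 | intermediate
15 | carbon monoxide | [C-]#[O+] | starting material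
16 | 2,6-bis(benzyloxy)-4-bromophenyl 3,4,5-tris(benzyloxy)benzoate | O=C(Oc1c(OCc2ccccc2)cc(Br)cc1OCc1ccccc1)c1cc(OCc2ccccc2)c(OCc2ccccc2)c(OCc2ccccc2)c1 | intermediate
17 | benzyl 7-({3,5-bis(benzyloxy)-4-[3,4,5-tris(benzyloxy)benzoyloxy]benzoyl}oxy)-2,2-diphenyl-1,3-benzodioxole-5-carboxylate | O=C(OCc1ccccc1)c1cc(OC(=O)c2cc(OCc3ccccc3)c(OC(=O)c3cc(OCc4ccccc4)c(OCc4ccccc4)c(OCc4ccccc4)c3)c(OCc3ccccc3)c2)c2OC(c3ccccc3)(c3ccccc3)Oc2c1 | intermediate
18 | 3-{[3,5-dihydroxy-4-(3,4,5-trihydroxybenzoyloxy)benzoyl]oxy}-4,5-dihydroxybenzoic acid | O=C(O)c1cc(O)c(O)c(OC(=O)c2cc(O)c(OC(=O)c3cc(O)c(O)c(O)c3)c(O)c2)c1 | target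

## Totals

Total step count: 9.
Longest linear sequence: 5 steps (steps 3, 4, 7, 8, 9 or steps 5, 6, 7, 8, 9).

## Three steps most likely to fail, with fallbacks

**Step 8 (highest risk).** The aryl bromide needs 80 °C, and at that temperature the phenoxide of 5 could trans-esterify the existing ring C–ring B aryl ester and scramble the depside. The fallback sets out from 11 and 5 and comes back to the route at 17; it changes the order of assembly, with the ring-B phenol masked as its aldehyde. Bromo-aldehyde 11 is carbonylatively coupled with phenol 5 (CO, Pd(OAc)2/Xantphos, Et3N, toluene, 80 °C). No depside ester is present at this stage, and exchange of the new ester with 5 is degenerate. This gives benzyl 7-{[3,5-bis(benzyloxy)-4-formylbenzoyl]oxy}-2,2-diphenyl-1,3-benzodioxole-5-carboxylate F1. Dakin oxidation (mCPBA, CH2Cl2) gives the aryl formate benzyl 7-{[3,5-bis(benzyloxy)-4-(formyloxy)benzoyl]oxy}-2,2-diphenyl-1,3-benzodioxole-5-carboxylate F2. Its formate is removed selectively (KHCO3, MeOH–THF, 0 °C; aryl formates solvolyse far faster than aryl benzoates) to give the phenol benzyl 7-{[3,5-bis(benzyloxy)-4-hydroxybenzoyl]oxy}-2,2-diphenyl-1,3-benzodioxole-5-carboxylate F3. F3 is then acylated carbonylatively with iodide 8 under the mild step-7 conditions (60 °C) to give 17.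

**Step 7.** The nucleophile is a di-ortho-substituted phenol that may capture the acylpalladium sluggishly, and prolonged heating would erode the I/Br selectivity. The fallback sets out from 8 and comes back at 16; it replaces direct capture at palladium by acyl transfer from an isolated active ester. Iodide 8 is carbonylated with the crystalline CO surrogate 2,4,6-trichlorophenyl formate (O=COc1c(Cl)cc(Cl)cc1Cl; Pd(OAc)2/Xantphos, Et3N, toluene, rt) to give 2,4,6-trichlorophenyl 3,4,5-tris(benzyloxy)benzoate F4. The acyl group is then transferred to phenol 14 (DMAP cat., Et3N, MeCN, 40 °C), driven by the much better trichlorophenoxide leaving group, to give 16.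

**Step 5.** Benzyl alkoxide and an aromatic aldehyde can undergo Tishchenko or Cannizzaro redox chemistry, and the second SNAr is slower than the first. The fallback sets out from 9 and comes back at 11; the benzyl ethers are made by Williamson alkylation instead of SNAr with benzyl alkoxide. Aldehyde 9 is treated with NaOMe in MeOH at reflux to give 4-bromo-2,6-dimethoxybenzaldehyde F5. Chelation-assisted demethylation (BBr3, CH2Cl2, −78 → 0 °C) gives 4-bromo-2,6-dihydroxybenzaldehyde F6, which is benzylated with benzyl bromide 2 (K2CO3, DMF, 50 °C) to give 11.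

## Further compounds

F1 | step 8 | benzyl 7-{[3,5-bis(benzyloxy)-4-formylbenzoyl]oxy}-2,2-diphenyl-1,3-benzodioxole-5-carboxylate | O=Cc1c(OCc2ccccc2)cc(cc1OCc1ccccc1)C(=O)Oc1cc(cc2OC(c3ccccc3)(c3ccccc3)Oc12)C(=O)OCc1ccccc1
F2 | step 8 | benzyl 7-{[3,5-bis(benzyloxy)-4-(formyloxy)benzoyl]oxy}-2,2-diphenyl-1,3-benzodioxole-5-carboxylate | O=COc1c(OCc2ccccc2)cc(cc1OCc1ccccc1)C(=O)Oc1cc(cc2OC(c3ccccc3)(c3ccccc3)Oc12)C(=O)OCc1ccccc1
F3 | step 8 | benzyl 7-{[3,5-bis(benzyloxy)-4-hydroxybenzoyl]oxy}-2,2-diphenyl-1,3-benzodioxole-5-carboxylate | Oc1c(OCc2ccccc2)cc(cc1OCc1ccccc1)C(=O)Oc1cc(cc2OC(c3ccccc3)(c3ccccc3)Oc12)C(=O)OCc1ccccc1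
F4 | step 7 | 2,4,6-trichlorophenyl 3,4,5-tris(benzyloxy)benzoate | O=C(Oc1c(Cl)cc(Cl)cc1Cl)c1cc(OCc2ccccc2)c(OCc2ccccc2)c(OCc2ccccc2)c1
F5 | step 5 | 4-bromo-2,6-dimethoxybenzaldehyde | COc1cc(Br)cc(OC)c1C=O
F6 | step 5 | 4-bromo-2,6-dihydroxybenzaldehyde | Oc1cc(Br)cc(O)c1C=O
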